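**Assumption:** the target has no stereocentre and the SMILES specifies no axial configuration, so it is made as the single achiral compound drawn; the "single enantiomer" condition needs no stereocontrol.

## Retrosynthetic overview

- Target ⇒ 2,5-dichloro-3,6-bis(indolyl)benzoquinone + NaOMe: both C–OMe bonds come last, by double vinylogous acyl substitution of chloride.
- Bis(indolyl)dichloroquinone ⇒ 2,5-dichloro-3-(indol-3-yl)benzoquinone + 2-(2-methylbut-3-en-2-yl)indole: the key C–C bond, by intermolecular acid-promoted Michael addition of indole C3 to the quinone, then re-oxidation.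
- Mono(indolyl)dichloroquinone ⇒ indole + 2,5-dichloro-1,4-benzoquinone, by the same Michael addition/oxidation.
- 2-(2-Methylbut-3-en-2-yl)indole ⇒ phenylhydrazone of 3,3-dimethylpent-4-en-2-one (Fischer) ⇒ prenylzinc bromide + acetonitrile.
- Ring order: the only ring built is the pyrrole ring of the substituted indole (Fischer step); the quinone ring, the benzene rings and the parent indole are bought.

## Route

**Step 1**
Reactants: 1 prenyl bromide (1-bromo-3-methylbut-2-ene); 2 acetonitrile
Product: 5 3,3-dimethylpent-4-en-2-one, via prenylzinc bromide 3 (not isolated), via bromozinc ketiminate 4 (not isolated)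
Conditions: Zn dust (1.3 equiv, TMSCl-activated), THF, 0 °C → rt; then MeCN (3 equiv), rt → 45 °C; then 1 M aq HCl, 0 °C → rt
Reagents that add atoms: water (O)
Why: Barbier/Blaise-type addition of an allylic zinc reagent to a nitrile proceeds with allylic transposition (γ-attack through a six-membered SE2′ transition state) to give the 1,1-dimethylallyl ketimine, the quaternary centre blocks a second addition, and acid hydrolysis gives the non-isomerisable β,γ-unsaturated ketone (no stereocentre).

**Step 2**
Reactants: 5 3,3-dimethylpent-4-en-2-one; 6 phenylhydrazine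
Product: 7 3,3-dimethylpent-4-en-2-one phenylhydrazone (E isomer major)
Conditions: PhNHNH2 (1.05 equiv), AcOH (cat.), EtOH, reflux, 2 h; concentrate, use crude under N2
Reagents that add atoms: none
Why: Hydrazone condensation of a methyl ketone is fast and quantitative under weak acid catalysis that leaves the 1,1-dimethylallyl group untouched; the C=N geometry is irrelevant because both isomers react through the same ene-hydrazine.

**Step 3**
Reactants: 7 3,3-dimethylpent-4-en-2-one phenylhydrazone
Product: 8 2-(2-methylbut-3-en-2-yl)-1H-indole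
Conditions: PCl3 (1.0 equiv), CH2Cl2, 0 °C → rt, 2 h; then ice-water
Reagents that add atoms: none
Why: Fischer indole synthesis under mild PCl3 promotion: the hydrazone can form an ene-hydrazine only toward the methyl group, so [3,3]-shift, cyclisation and loss of ammonia give only the 2-substituted, 3-unsubstituted indole, at a temperature where the acid-labile tertiary allyl group survives.

**Step 4**
Reactants: 9 indole; 10 2,5-dichloro-1,4-benzoquinone
Product: 12 2,5-dichloro-3-(1H-indol-3-yl)cyclohexa-2,5-diene-1,4-dione, via indolyl dichlorohydroquinone 11 (not isolated)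
Conditions: 10 (1.2 equiv), conc. HCl (0.5 equiv), THF, rt, 16 h; then DDQ (1.1 equiv), rt, 1 h
Reagents that add atoms: none
Why: Acid-promoted intermolecular Michael addition of the enamine-like indole C3 to the protonated quinone occurs at an unsubstituted ring carbon (the two are equivalent), the adduct tautomerises to the hydroquinone, and DDQ re-oxidises it to the quinone, the slight excess of 10 limiting double addition.

**Step 5**
Reactants: 12 2,5-dichloro-3-(1H-indol-3-yl)cyclohexa-2,5-diene-1,4-dione; 8 2-(2-methylbut-3-en-2-yl)-1H-indole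
Product: 14 2,5-dichloro-3-(1H-indol-3-yl)-6-[2-(2-methylbut-3-en-2-yl)-1H-indol-3-yl]cyclohexa-2,5-diene-1,4-dione, via bis-indolyl dichlorohydroquinone 13 (not isolated)
Conditions: 8 (1.2 equiv), AcOH, rt → 45 °C, 24–48 h; then DDQ (1.1 equiv), THF, rt, 1 h
Reagents that add atoms: none
Why: Second intermolecular Michael addition, in which C3 of the electron-rich 2-alkylindole attacks the only remaining C–H position of quinone 12 (para to the first indole), promoted by acetic acid because mineral acid would ionise the tertiary allyl group, followed by DDQ oxidation of the hydroquinone.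

**Step 6**
Reactants: 14 2,5-dichloro-3-(1H-indol-3-yl)-6-[2-(2-methylbut-3-en-2-yl)-1H-indol-3-yl]cyclohexa-2,5-diene-1,4-dione
Product: 15 2,5-dimethoxy-3-(1H-indol-3-yl)-6-[2-(2-methylbut-3-en-2-yl)-1H-indol-3-yl]cyclohexa-2,5-diene-1,4-dione (target)
Conditions: NaOMe (6 equiv), anhydrous MeOH/THF, 0 °C → rt; then AcOH, aq NH4Cl
Reagents that add atoms: sodium methoxide ([Na+].[O-]C)
Why: Each C–Cl is a vinylogous acid chloride, so methoxide replaces the two chlorides in turn by conjugate addition–elimination; excluding water stops the reaction at the bis(methyl ether), and the indole N–H groups are only reversibly deprotonated and return on quench.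

## Compound list

1 | prenyl bromide (1-bromo-3-methylbut-2-ene) | CC(C)=CCBr | starting material
2 | acetonitrile | CC#N | starting material
3 | prenylzinc bromide [(3-methylbut-2-en-1-yl)zinc bromide] | CC(C)=CC[Zn]Br | intermediate (not isolated)
4 | bromozinc ketiminate (N-bromozincio imine of 3,3-dimethylpent-4-en-2-one) | CC(=N[Zn]Br)C(C)(C)C=C | intermediate (not isolated)
5 | 3,3-dimethylpent-4-en-2-one | CC(=O)C(C)(C)C=C | intermediate
6 | phenylhydrazine | NNc1ccccc1 | starting material
7 | (E)-1-(3,3-dimethylpent-4-en-2-ylidene)-2-phenylhydrazine | C/C(=N\Nc1ccccc1)C(C)(C)C=C | intermediate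
8 | 2-(2-methylbut-3-en-2-yl)-1H-indole | C=CC(C)(C)c1cc2ccccc2[nH]1 | intermediate
9 | indole | c1ccc2[nH]ccc2c1 | starting material
10 | 2,5-dichloro-1,4-benzoquinone | O=C1C=C(Cl)C(=O)C=C1Cl | starting material
11 | 2,5-dichloro-3-(1H-indol-3-yl)benzene-1,4-diol | Oc1cc(Cl)c(O)c(-c2c[nH]c3ccccc23)c1Cl | intermediate (not isolated)
12 | 2,5-dichloro-3-(1H-indol-3-yl)cyclohexa-2,5-diene-1,4-dione | O=C1C=C(Cl)C(=O)C(c2c[nH]c3ccccc23)=C1Cl | intermediate
13 | 2,5-dichloro-3-(1H-indol-3-yl)-6-[2-(2-methylbut-3-en-2-yl)-1H-indol-3-yl]benzene-1,4-diol | Oc1c(Cl)c(-c2c[nH]c3ccccc23)c(O)c(Cl)c1-c1c(C(C)(C)C=C)[nH]c2ccccc12 | intermediate (not isolated)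
14 | 2,5-dichloro-3-(1H-indol-3-yl)-6-[2-(2-methylbut-3-en-2-yl)-1H-indol-3-yl]cyclohexa-2,5-diene-1,4-dione | O=C1C(Cl)=C(c2c[nH]c3ccccc23)C(=O)C(Cl)=C1c1c(C(C)(C)C=C)[nH]c2ccccc12 | intermediate
15 | 2,5-dimethoxy-3-(1H-indol-3-yl)-6-[2-(2-methylbut-3-en-2-yl)-1H-indol-3-yl]cyclohexa-2,5-diene-1,4-dione | C=CC(C)(C)c1[nH]c2ccccc2c1C1=C(OC)C(=O)C(c2c[nH]c3ccccc23)=C(OC)C1=O | target

## Step count and risk

Total steps: 6. Longest linear sequence: 5 (steps 1, 2, 3, 5, 6); step 4 is a one-step branch.

**Step 5 (highest risk).** A 2-tert-alkylindole must attack a quinone already made less electrophilic by an indolyl donor, under acid mild enough to spare the tertiary allyl group. The fallback reverses the order of the two conjugate additions; it sets out from 8 and 10 and comes back to the route at 13. Indole 8 is stirred with an excess (3 equiv) of the unsubstituted, more electrophilic quinone 10 in AcOH/THF to give 2,5-dichloro-3-[2-(2-methylbut-3-en-2-yl)-1H-indol-3-yl]benzene-1,4-diol F4. DDQ oxidises this in the same flask to 2,5-dichloro-3-[2-(2-methylbut-3-en-2-yl)-1H-indol-3-yl]cyclohexa-2,5-diene-1,4-dione F5. The small, unhindered indole 9 is then added to F5 (AcOH/THF, rt) to give hydroquinone 13, from which DDQ oxidation to 14 and step 6 follow as written.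

**Step 3.** The Fischer cyclisation of a methyl ketone hydrazone to a 3-unsubstituted indole is demanding, and the acid set free can ionise or cyclise the 1,1-dimethylallyl group. The fallback builds the pyrrole ring by alkyne hydroamination instead; it sets out from 5 and comes back at 8. Ketone 5 is enolised on its only enolisable side (LDA, THF, −78 °C) and trapped with ClP(O)(OEt)2 to give diethyl 3,3-dimethylpenta-1,4-dien-2-yl phosphate F1. A second treatment with LDA (2.2 equiv, −78 °C → rt) eliminates diethyl phosphate to give 3,3-dimethylpent-1-en-4-yne F2, kept as a THF solution because it is volatile. Sonogashira coupling with commercial 2-iodoaniline (Nc1ccccc1I; PdCl2(PPh3)2, CuI, Et3N, rt) gives 2-(3,3-dimethylpent-4-en-1-yn-1-yl)aniline F3. Base-mediated 5-endo-dig cyclisation (KOt-Bu, NMP, rt) then gives 8 with no acid present at any stage.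

**Step 6.** Substitution may stall at the mono-methoxy stage because the deprotonated indoles deactivate the quinone, or run on to the hydroxyquinone if moisture is present. The fallback goes deliberately through the dihydroxyquinone; it sets out from 14 and comes back at 15. Compound 14 is heated with NaOH in MeOH/H2O at reflux and acidified to give 2,5-dihydroxy-3-(1H-indol-3-yl)-6-[2-(2-methylbut-3-en-2-yl)-1H-indol-3-yl]cyclohexa-2,5-diene-1,4-dione F6. The two vinylogous-acid hydroxyls of F6 are then O-methylated selectively with TMSCHN2 (MeOH/CH2Cl2, 0 °C → rt), which does not touch the indole N–H groups, to give 15.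

## Further compounds

F1 | step 3 | diethyl 3,3-dimethylpenta-1,4-dien-2-yl phosphate | C=C(OP(=O)(OCC)OCC)C(C)(C)C=C
F2 | step 3 | 3,3-dimethylpent-1-en-4-yne | C#CC(C)(C)C=C
F3 | step 3 | 2-(3,3-dimethylpent-4-en-1-yn-1-yl)aniline | Nc1ccccc1C#CC(C)(C)C=C
F4 | step 5 | 2,5-dichloro-3-[2-(2-methylbut-3-en-2-yl)-1H-indol-3-yl]benzene-1,4-diol | Oc1cc(Cl)c(O)c(-c2c(C(C)(C)C=C)[nH]c3ccccc23)c1Cl
F5 | step 5 | 2,5-dichloro-3-[2-(2-methylbut-3-en-2-yl)-1H-indol-3-yl]cyclohexa-2,5-diene-1,4-dione | O=C1C=C(Cl)C(=O)C(c2c(C(C)(C)C=C)[nH]c3ccccc23)=C1Cl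
F6 | step 6 | 2,5-dihydroxy-3-(1H-indol-3-yl)-6-[2-(2-methylbut-3-en-2-yl)-1H-indol-3-yl]cyclohexa-2,5-diene-1,4-dione | C=CC(C)(C)c1[nH]c2ccccc2c1C1=C(O)C(=O)C(c2c[nH]c3ccccc23)=C(O)C1=O
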